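**Retrosynthetic overview**

1. Ring A is the 1-methylcyclohexene (C1 bears CH3, C2 is the alkene CH, C3 bears ring D, C4 bears the ketone to ring B, C5 bears ring C, C6 is CH2); ring E is the 4-hydroxyphenyl of the cinnamoyl group on ring D. Ring A is cut across C3–C4 and C5–C6 into an (E)-1-aryl-3-methylbuta-1,3-diene (rings D and E) and an (E)-chalcone (rings B and C).
2. Enabling feature: the free 2'-hydroxyl of ring B sits ortho to the C4 ketone. This ortho-hydroxyaryl ketone chelates boron through the phenol oxygen and the ketone oxygen, which lowers the LUMO of the enone that becomes C4–C5, locks it s-cis and places a chiral biaryl diol beside it. All six other phenols are acetates, so no other carbonyl can bind boron.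
3. Both partners come from one aryl iodide, 3-iodo-2,4-dihydroxyacetophenone. Claisen–Schmidt condensation builds each chalcone, the MOM groups are exchanged for acetates, and Suzuki coupling installs the (E)-3-methylbut-1-enyl chain (ring B) or the (E)-3-methylbuta-1,3-dienyl chain (ring D) after all acid steps.
4. Ring order: rings B, C, D and E are purchased arenes. Ring A is the only ring made and is closed last, by an enantioselective endo [4+2] cycloaddition that sets C3, C4 and C5 together; global deacetylation then gives the target.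

Key step: step 14

Assumption: (R)-VANOL is taken, from a simple model of the spiro-borate, to be the ligand antipode that leaves the alpha-Si/beta-Si face of the chelated enone open; the induction is ligand-controlled, so (S)-VANOL would be used instead, with nothing else changed, if the opposite sense were found.

**Step 1**
Reactants: 1 2,4-dihydroxyacetophenone
Product: 2 1-(2,4-dihydroxy-3-iodophenyl)ethanone
Conditions: I2, HIO3, EtOH/H2O, rt
Reagents that add atoms: iodine, II; iodic acid, O[I](=O)=O
Why: Electrophilic aromatic iodination with the iodine/iodic acid couple should take place at C3, the position activated by both flanking hydroxyls, and it uses all iodine atoms.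

**Step 2**
Reactants: 2 1-(2,4-dihydroxy-3-iodophenyl)ethanone
Product: 3 1-[2-hydroxy-3-iodo-4-(methoxymethoxy)phenyl]ethanone
Conditions: MOMCl (1.1 equiv), K2CO3, acetone, 0 °C to rt
Reagents that add atoms: chloromethyl methyl ether, COCCl
Why: Williamson-type O-alkylation should be selective for the 4-hydroxyl because the 2-hydroxyl is hydrogen-bonded to the acetyl carbonyl and is the weaker nucleophile.

**Step 3**
Reactants: 4 2,4-dihydroxybenzaldehyde
Product: 5 2,4-bis(methoxymethoxy)benzaldehyde
Conditions: MOMCl (3 equiv), K2CO3, acetone, reflux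
Reagents that add atoms: chloromethyl methyl ether, COCCl
Why: Exhaustive O-alkylation with excess reagent and heat should also engage the chelated 2-hydroxyl, giving a base-stable aldehyde for the crossed aldol step.

**Step 4**
Reactants: 3 1-[2-hydroxy-3-iodo-4-(methoxymethoxy)phenyl]ethanone; 5 2,4-bis(methoxymethoxy)benzaldehyde
Product: 6 (E)-3-[2,4-bis(methoxymethoxy)phenyl]-1-[2-hydroxy-3-iodo-4-(methoxymethoxy)phenyl]prop-2-en-1-one
Conditions: KOH (50% aq), EtOH, 0 °C to rt; then dilute HCl to pH 5 at 0 °C
Reagents that add atoms: none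
Why: Claisen–Schmidt condensation of the methyl ketone with a non-enolisable aldehyde, followed by E1cB dehydration, should give the thermodynamically favoured E-enone, and the aryl iodide and MOM ethers are stable to hydroxide.

**Step 5**
Reactants: 6 (E)-3-[2,4-bis(methoxymethoxy)phenyl]-1-[2-hydroxy-3-iodo-4-(methoxymethoxy)phenyl]prop-2-en-1-one
Product: 7 (E)-1-(2,4-dihydroxy-3-iodophenyl)-3-(2,4-dihydroxyphenyl)prop-2-en-1-one
Conditions: 3 M HCl (aq), MeOH/THF, 40 °C
Reagents that add atoms: none
Why: Acid-catalysed acetal methanolysis removes the three MOM groups at a stage where no acid-sensitive styrene or diene is present, and the mild temperature limits cyclisation of the hydroxychalcone.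

**Step 6**
Reactants: 7 (E)-1-(2,4-dihydroxy-3-iodophenyl)-3-(2,4-dihydroxyphenyl)prop-2-en-1-one
Product: 8 (E)-1-(4-acetoxy-2-hydroxy-3-iodophenyl)-3-(2,4-diacetoxyphenyl)prop-2-en-1-one
Conditions: Ac2O (3.3 equiv), pyridine, CH2Cl2, 0 °C
Reagents that add atoms: acetic anhydride, CC(=O)OC(C)=O
Why: Selective O-acetylation should leave the 2'-hydroxyl free because it is hydrogen-bonded to the ketone and flanked by iodine, while the three ordinary phenols acylate quickly.

**Step 7**
Reactants: 9 3-methylbut-1-yne; 10 pinacolborane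
Product: 11 (E)-4,4,5,5-tetramethyl-2-(3-methylbut-1-en-1-yl)-1,3,2-dioxaborolane
Conditions: Cp2Zr(H)Cl (5 mol%), Et3N (10 mol%), neat, sealed tube, 60 °C
Reagents that add atoms: none
Why: Zirconium-catalysed hydroboration of a terminal alkyne is a syn, anti-Markovnikov addition and should give the E-alkenylboronate only.

**Step 8**
Reactants: 8 (E)-1-(4-acetoxy-2-hydroxy-3-iodophenyl)-3-(2,4-diacetoxyphenyl)prop-2-en-1-one; 11 (E)-4,4,5,5-tetramethyl-2-(3-methylbut-1-en-1-yl)-1,3,2-dioxaborolane
Product: 12 (E)-1-[4-acetoxy-2-hydroxy-3-[(E)-3-methylbut-1-en-1-yl]phenyl]-3-(2,4-diacetoxyphenyl)prop-2-en-1-one (the dienophile)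
Conditions: Pd(dppf)Cl2 (5 mol%), CsF (3 equiv), dry THF, 60 °C, argon
Reagents that add atoms: none
Why: Suzuki–Miyaura coupling proceeds with retention of the E-alkenyl geometry, and anhydrous fluoride activation is chosen so that the aryl acetates are not hydrolysed.

**Step 9**
Reactants: 3 1-[2-hydroxy-3-iodo-4-(methoxymethoxy)phenyl]ethanone; 13 4-(methoxymethoxy)benzaldehyde
Product: 14 (E)-1-[2-hydroxy-3-iodo-4-(methoxymethoxy)phenyl]-3-[4-(methoxymethoxy)phenyl]prop-2-en-1-one
Conditions: KOH (50% aq), EtOH, 0 °C to rt; then dilute HCl to pH 5 at 0 °C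
Reagents that add atoms: none
Why: The same Claisen–Schmidt condensation and E1cB dehydration should give the E-chalcone that carries rings D and E.

**Step 10**
Reactants: 14 (E)-1-[2-hydroxy-3-iodo-4-(methoxymethoxy)phenyl]-3-[4-(methoxymethoxy)phenyl]prop-2-en-1-one
Product: 15 (E)-1-(2,4-dihydroxy-3-iodophenyl)-3-(4-hydroxyphenyl)prop-2-en-1-one
Conditions: 3 M HCl (aq), MeOH/THF, 40 °C
Reagents that add atoms: none
Why: Acid-catalysed acetal methanolysis removes both MOM groups before the acid-labile diene is introduced.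

**Step 11**
Reactants: 15 (E)-1-(2,4-dihydroxy-3-iodophenyl)-3-(4-hydroxyphenyl)prop-2-en-1-one
Product: 16 (E)-1-(2,4-diacetoxy-3-iodophenyl)-3-(4-acetoxyphenyl)prop-2-en-1-one
Conditions: Ac2O (6 equiv), pyridine, DMAP (10 mol%), rt
Reagents that add atoms: acetic anhydride, CC(=O)OC(C)=O
Why: DMAP-catalysed exhaustive acetylation also caps the chelated 2'-hydroxyl, which removes the only group through which this enone could bind boron and blocks chromene formation from the later ortho-dienyl phenol.

**Step 12**
Reactants: 17 2-methylbut-1-en-3-yne; 10 pinacolborane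
Product: 18 (E)-4,4,5,5-tetramethyl-2-(3-methylbuta-1,3-dien-1-yl)-1,3,2-dioxaborolane
Conditions: Cp2Zr(H)Cl (5 mol%), Et3N (10 mol%), neat, sealed tube, 50 °C
Reagents that add atoms: none
Why: Zirconium-catalysed syn hydroboration is chemoselective for the terminal alkyne over the 1,1-disubstituted alkene and should give the E-dienylboronate.

**Step 13**
Reactants: 16 (E)-1-(2,4-diacetoxy-3-iodophenyl)-3-(4-acetoxyphenyl)prop-2-en-1-one; 18 (E)-4,4,5,5-tetramethyl-2-(3-methylbuta-1,3-dien-1-yl)-1,3,2-dioxaborolane
Product: 19 (E)-1-[2,4-diacetoxy-3-[(E)-3-methylbuta-1,3-dien-1-yl]phenyl]-3-(4-acetoxyphenyl)prop-2-en-1-one (the diene)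
Conditions: Pd(dppf)Cl2 (5 mol%), CsF (3 equiv), BHT (trace), dry THF, 55 °C, argon
Reagents that add atoms: none
Why: Suzuki–Miyaura coupling with retention of alkene geometry installs the E-diene between two acetoxy groups under base-poor conditions that spare the acetates, and both ortho oxygens are capped so the diene cannot cyclise onto a phenol.

**Step 14**
Reactants: 12 (E)-1-[4-acetoxy-2-hydroxy-3-[(E)-3-methylbut-1-en-1-yl]phenyl]-3-(2,4-diacetoxyphenyl)prop-2-en-1-one; 19 (E)-1-[2,4-diacetoxy-3-[(E)-3-methylbuta-1,3-dien-1-yl]phenyl]-3-(4-acetoxyphenyl)prop-2-en-1-one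
Product: 22 endo cycloadduct hexaacetate of (3S,4R,5S) configuration at ring A (ring B 2'-hydroxyl free; the six other phenols acetylated), via dienophile VANOL-borate chelate 20 (not isolated), via cycloadduct VANOL-borate chelate 21 (not isolated)
Conditions: (R)-VANOL (1.2 equiv), BH3·THF (1.2 equiv), AcOH (1.2 equiv), THF, rt until H2 evolution ends; add 12, rt; then 19 (1.5 equiv), PhCF3, 5 Å molecular sieves, 25–40 °C; H2O work-up, ligand recovered on chromatography
Reagents that add atoms: none
Why: Ligand exchange puts boron on the ring-B 2'-oxygen and the ketone oxygen, giving spiro-borate 20 whose s-cis enone has a lowered LUMO, and the E-diene 19 then adds in a concerted, asynchronous, suprafacial [4+2] event; the closest known reaction type is the chiral boron–biaryldiol-promoted Diels–Alder reaction of 2'-hydroxychalcones with 1-aryl-3-methylbutadienes. Ring A closes by intermolecular cycloaddition in which C3–C4 and C5–C6 form in the same operation and C1=C2 arises from the central bond of the diene. C4 and C5 should come out trans because the E-enone geometry is transferred suprafacially, and C3 should come out cis to the C4 acyl group because the flat chelated aroyl unit lies endo under the E-diene (secondary overlap with the diene and stacking with ring D). The absolute configuration of all three centres is set by the (R)-VANOL borate, whose naphthol wall covers the alpha-Re/beta-Re face of the enone so that bonding occurs on the alpha-Si/beta-Si face, giving (3S,4R,5S). Chemoselectivity is secured because only 12 has a free ortho-hydroxy ketone (the enone of 19 carries a 2'-acetate and the styrene of 12 is not a diene), and regioselectivity because the CH2 terminus of 19, which has the largest HOMO coefficient owing to both the 1-aryl and the 3-methyl group, attacks the beta carbon of the chelated enone. Endo against exo is the least secure of the selectivities, and the exo isomer, should it form, would be removed by chromatography at this stage.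

**Step 15**
Reactants: 22 endo cycloadduct hexaacetate of (3S,4R,5S) configuration
Product: 23 target CNP0140882.1, (3S,4R,5S) at ring A
Conditions: K2CO3 (8 equiv), degassed MeOH, 0 °C to rt, argon; AcOH to pH 6
Reagents that add atoms: none
Why: Base-mediated transesterification (Zemplén-type methanolysis) of the six aryl acetates needs no acid, so acid-driven ketalisation of the C4 ketone by the ring C and ring D phenols and cyclisation of the ortho-hydroxystyrene are avoided, and no stereocentre is touched.

**Compound list**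

1 | 2,4-dihydroxyacetophenone | CC(=O)c1ccc(O)cc1O | starting material
2 | 1-(2,4-dihydroxy-3-iodophenyl)ethanone | CC(=O)c1ccc(O)c(I)c1O | intermediate
3 | 1-[2-hydroxy-3-iodo-4-(methoxymethoxy)phenyl]ethanone | CC(=O)c1ccc(OCOC)c(I)c1O | intermediate
4 | 2,4-dihydroxybenzaldehyde | O=Cc1ccc(O)cc1O | starting material
5 | 2,4-bis(methoxymethoxy)benzaldehyde | COCOc1ccc(C=O)c(OCOC)c1 | intermediate
6 | (E)-3-[2,4-bis(methoxymethoxy)phenyl]-1-[2-hydroxy-3-iodo-4-(methoxymethoxy)phenyl]prop-2-en-1-one | O=C(/C=C/c1ccc(OCOC)cc1OCOC)c1ccc(OCOC)c(I)c1O | intermediate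
7 | (E)-1-(2,4-dihydroxy-3-iodophenyl)-3-(2,4-dihydroxyphenyl)prop-2-en-1-one | O=C(/C=C/c1ccc(O)cc1O)c1ccc(O)c(I)c1O | intermediate
8 | (E)-1-(4-acetoxy-2-hydroxy-3-iodophenyl)-3-(2,4-diacetoxyphenyl)prop-2-en-1-one | O=C(/C=C/c1ccc(OC(C)=O)cc1OC(C)=O)c1ccc(OC(C)=O)c(I)c1O | intermediate
9 | 3-methylbut-1-yne | CC(C)C#C | starting material
10 | pinacolborane (4,4,5,5-tetramethyl-1,3,2-dioxaborolane) | CC1(C)OBOC1(C)C | starting material
11 | (E)-4,4,5,5-tetramethyl-2-(3-methylbut-1-en-1-yl)-1,3,2-dioxaborolane | CC(C)/C=C/B1OC(C)(C)C(C)(C)O1 | intermediate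
12 | (E)-1-[4-acetoxy-2-hydroxy-3-[(E)-3-methylbut-1-en-1-yl]phenyl]-3-(2,4-diacetoxyphenyl)prop-2-en-1-one (dienophile) | O=C(/C=C/c1ccc(OC(C)=O)cc1OC(C)=O)c1ccc(OC(C)=O)c(/C=C/C(C)C)c1O | intermediate
13 | 4-(methoxymethoxy)benzaldehyde | COCOc1ccc(C=O)cc1 | starting material
14 | (E)-1-[2-hydroxy-3-iodo-4-(methoxymethoxy)phenyl]-3-[4-(methoxymethoxy)phenyl]prop-2-en-1-one | O=C(/C=C/c1ccc(OCOC)cc1)c1ccc(OCOC)c(I)c1O | intermediate
15 | (E)-1-(2,4-dihydroxy-3-iodophenyl)-3-(4-hydroxyphenyl)prop-2-en-1-one | O=C(/C=C/c1ccc(O)cc1)c1ccc(O)c(I)c1O | intermediate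
16 | (E)-1-(2,4-diacetoxy-3-iodophenyl)-3-(4-acetoxyphenyl)prop-2-en-1-one | O=C(/C=C/c1ccc(OC(C)=O)cc1)c1ccc(OC(C)=O)c(I)c1OC(C)=O | intermediate
17 | 2-methylbut-1-en-3-yne | CC(=C)C#C | starting material
18 | (E)-4,4,5,5-tetramethyl-2-(3-methylbuta-1,3-dien-1-yl)-1,3,2-dioxaborolane | CC(=C)/C=C/B1OC(C)(C)C(C)(C)O1 | intermediate
19 | (E)-1-[2,4-diacetoxy-3-[(E)-3-methylbuta-1,3-dien-1-yl]phenyl]-3-(4-acetoxyphenyl)prop-2-en-1-one (diene) | CC(=C)/C=C/c1c(OC(C)=O)ccc(C(=O)/C=C/c2ccc(OC(C)=O)cc2)c1OC(C)=O | intermediate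
20 | spiro-borate of 12 with (R)-VANOL: boron bound to both ligand oxygens, the ring-B 2'-oxygen and the ketone oxygen (ligand axis R, given by name) | CC(C)/C=C/c1c(OC(C)=O)ccc2c1O[B-]3(Oc4c(-c5c(O3)c6ccccc6cc5-c5ccccc5)c(-c5ccccc5)cc5ccccc45)[O+]=C2/C=C/c1ccc(OC(C)=O)cc1OC(C)=O | intermediate
21 | spiro-borate of cycloadduct 22 with (R)-VANOL, (3S,4R,5S) at ring A (ligand axis R, given by name) | CC1=C[C@H](c2c(OC(C)=O)ccc(C(=O)/C=C/c3ccc(OC(C)=O)cc3)c2OC(C)=O)[C@H](C2=[O+][B-]3(Oc4c(-c5c(O3)c6ccccc6cc5-c5ccccc5)c(-c5ccccc5)cc5ccccc45)Oc3c2ccc(OC(C)=O)c3/C=C/C(C)C)[C@@H](c2ccc(OC(C)=O)cc2OC(C)=O)C1 | intermediate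
22 | endo cycloadduct hexaacetate, (3S,4R,5S) at ring A: C3 ring D (2,6-diacetoxy-3-[(E)-4-acetoxycinnamoyl]phenyl) cis to the C4 aroyl group (4-acetoxy-2-hydroxy-3-[(E)-3-methylbut-1-enyl]benzoyl), which is trans to C5 ring C (2,4-diacetoxyphenyl) | CC1=C[C@H](c2c(OC(C)=O)ccc(C(=O)/C=C/c3ccc(OC(C)=O)cc3)c2OC(C)=O)[C@H](C(=O)c2ccc(OC(C)=O)c(/C=C/C(C)C)c2O)[C@@H](c2ccc(OC(C)=O)cc2OC(C)=O)C1 | intermediate
23 | CNP0140882.1, (3S,4R,5S) at ring A, heptaphenol | CC1=C[C@H](c2c(O)ccc(C(=O)/C=C/c3ccc(O)cc3)c2O)[C@H](C(=O)c2ccc(O)c(/C=C/C(C)C)c2O)[C@@H](c2ccc(O)cc2O)C1 | target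

**Step count and risks**

Total step count: 15. Longest linear sequence: 8 steps (1, 2, 4, 5, 6, 8, 14, 15; the branch 1, 2, 9, 10, 11, 13, 14, 15 is equally long).

Steps most likely to fail:

Step 14. The cycloaddition may lose endo/exo and facial discrimination through a ligand-free or uncatalysed background pathway, and the diene may be consumed by oligomerisation before it reacts. Fallback, setting out from 12 and 19: cycloaddition catalysed by silver nanoparticles on SiO2 (zerovalent silver; CH2Cl2, 50 °C), a known endo-favouring activation of 2'-hydroxychalcones without any chiral ligand, should give the racemic endo adduct, that is 22 together with its mirror-image hexaacetate F1. Preparative chromatography on a chiral stationary phase then separates the two, and the route is rejoined at 22.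

Step 13. The coupling may stall at the doubly ortho-substituted aryl iodide, fluoride may strip or scramble acetyl groups, and the dienylboronate or the product diene may polymerise under palladium and heat. Fallback, setting out from 16: Heck coupling with 2-methylbut-3-en-2-ol (Pd(OAc)2, P(o-tol)3, Et3N, MeCN, 80 °C) should give the E-configured tertiary allylic alcohol F2. Dehydration with Burgess reagent (toluene, 50 °C), which can only remove a methyl hydrogen, then forms the isopropenyl unit, and the route is rejoined at 19.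

Step 8. The free 2'-phenoxide formed under fluoride may attack acetates of a second molecule (acetyl migration or loss), and protodeiodination may compete with the coupling. Fallback, setting out from 3: Suzuki coupling with 11 under ordinary aqueous conditions (Pd(dppf)Cl2, K2CO3, dioxane/H2O, 80 °C), before any acetate is present, should give the butenyl acetophenone F3. Claisen–Schmidt condensation of F3 with 5 (KOH, EtOH) gives the tri-MOM chalcone F4, brief acetal methanolysis (HCl, MeOH, rt) gives the free tetrahydroxychalcone F5, and selective triacetylation (Ac2O, pyridine, 0 °C) rejoins the route at 12.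

**Further compounds**

F1 | step 14 | enantiomer of 22, (3R,4S,5R) endo cycloadduct hexaacetate | CC1=C[C@@H](c2c(OC(C)=O)ccc(C(=O)/C=C/c3ccc(OC(C)=O)cc3)c2OC(C)=O)[C@@H](C(=O)c2ccc(OC(C)=O)c(/C=C/C(C)C)c2O)[C@H](c2ccc(OC(C)=O)cc2OC(C)=O)C1
F2 | step 13 | (E)-1-[2,4-diacetoxy-3-[(E)-3-hydroxy-3-methylbut-1-en-1-yl]phenyl]-3-(4-acetoxyphenyl)prop-2-en-1-one | CC(C)(O)/C=C/c1c(OC(C)=O)ccc(C(=O)/C=C/c2ccc(OC(C)=O)cc2)c1OC(C)=O
F3 | step 8 | 1-[2-hydroxy-4-(methoxymethoxy)-3-[(E)-3-methylbut-1-en-1-yl]phenyl]ethanone | CC(=O)c1ccc(OCOC)c(/C=C/C(C)C)c1O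
F4 | step 8 | (E)-3-[2,4-bis(methoxymethoxy)phenyl]-1-[2-hydroxy-4-(methoxymethoxy)-3-[(E)-3-methylbut-1-en-1-yl]phenyl]prop-2-en-1-one | O=C(/C=C/c1ccc(OCOC)cc1OCOC)c1ccc(OCOC)c(/C=C/C(C)C)c1O
F5 | step 8 | (E)-1-[2,4-dihydroxy-3-[(E)-3-methylbut-1-en-1-yl]phenyl]-3-(2,4-dihydroxyphenyl)prop-2-en-1-one | O=C(/C=C/c1ccc(O)cc1O)c1ccc(O)c(/C=C/C(C)C)c1O
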